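Late in this flask, the maple run followed so far, the left-handed substrate holds level, 26.9% at 1.50 min and 28.5% at 6.00 min, yet the left-handed product gains just 4.6 percentage points between 3.00 min and 6.00 min. What I do at 10 min hangs on what has faded, and I suspect the partner, which also goes into self-condensation product.

| flask | left-handed substrate | right-handed substrate | partner | catalyst | remark | time |
|---|---|---|---|---|---|---|
| maple | 20 mM | 20 mM | 3 equiv | 5 mol% | the very flask that is asked about, followed so far |  |
| flask | 20 mM | 20 mM | 3.00 equiv | 5 mol% |  | 10 min |

maple run (percent of the left-handed substrate and right-handed substrate together charged)

| time / min | left-handed product / % | left-handed substrate / % |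
|---|---|---|
| 0.500 | 19.6 | 31.7 |
| 0.833 | 24.5 | 29.3 |
| 1.50 | 29.3 | 26.9 |
| 3.00 | 37.1 | 28.6 |
| 6.00 | 41.7 | 28.5 |

(scatter of a reading: 1 percentage point)

- teal: at 10 min add partner, 50.0% of the amount charged, then wait 20 min
- green: at 10 min take out 90% of the left-handed product then present, then wait 20 min
- violet: change nothing and wait 20 min more
- blue: at 10 min add catalyst, 100% of the amount charged, then wait 20 min

- catalyst is single-handed; left-handed substrate and right-handed substrate are mirror images of each other, charged as a racemate, each of them at the stated concentration
- left-handed product that was removed still counts
- steps thought possible: partner + catalyst + left-handed substrate -> catalyst + left-handed product; left-handed substrate <-> right-handed substrate; partner + catalyst + right-handed substrate -> catalyst + right-handed product; 2 partner -> self-condensation product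
- additions bring no volume worth counting

* left-handed product, in percent of the left-handed substrate and right-handed substrate together first charged, at 10 min
* which option adds most left-handed product ("none" when 2 percentage points or less is all one gets) (teal / green / violet / blue / none)
* left-handed product present, with what was taken out counted in, in percent of the left-handed substrate and right-handed substrate together first charged, after green
* left-handed product present, with what was taken out counted in, in percent of the left-handed substrate and right-handed substrate together first charged, after blue

With catalyst and substrate steady, the way to product goes as c(partner) (pseudo-first-order) and self-condensation as c(partner) squared, so the share of partner reaching product is s/(s + c(partner)), with s proportional to c(catalyst) and c(left-handed substrate). Integrating that share over falling partner removes time: a dose c of partner is worth W = s ln(1 + c/s) of product. I set W of the whole charge, 60.0 mM, equal to the last reading, 16.7 mM, and solve by repeated substitution. That gives 7.74 mM, the crossover level s, at which both ways take partner equally.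

Teal brings 30.0 mM. It meets left-handed substrate at 28.5%, while I put the level that met the charged partner midway between the start and that reading, at 39.2%, so my s shrinks to 5.62 mM and W gives 26 points. Green, violet and blue bring no partner, so I hold the present value and those options near 41.7%, and I would charge partner.

The forecast gives 43.5% now, teal as best on the ground that “Fresh partner restarts the reaction”, 45.5% after green and 48% after blue; my figure for green and blue is lower.

The flask gives 41.9% at 10 min, 42.4% after green and 42.4% after blue, and teal adds 23 points.

    partner + catalyst + left-handed substrate → catalyst + left-handed product (k = 490 M⁻² s⁻¹)
    left-handed substrate ⇌ right-handed substrate (k = 0.00490 s⁻¹)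
    partner + catalyst + right-handed substrate → catalyst + right-handed product (k = 9.51 M⁻² s⁻¹)
    2 partner → self-condensation product (k = 0.422 M⁻¹ s⁻¹)

Partner stands at 0.368% of its charge at 10.0 min, and W of that rest is 0.54 points, beside the 0.53 points that waiting adds. In the neighbour with 2 mol% of catalyst, s scaled on catalyst with the substrate level held is 3.09 mM, and W of the full charge gives 23.3% against the 25.2% that neighbour holds at 10 min. Left until 100 min, this flask holds partner at 0%, left-handed substrate at 28.2% and right-handed substrate at 28.2%, and its left-handed product stands at 42.4%, 0.50 points above its value at 10 min.

Readings and results were generated by integration on assumed constants, noise included.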